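The plan rests on cutting ring C at O1–C2 and C3–C4. This exploits the salicyl pattern of ring A, in which O1 and the C4 carbonyl carbon sit on the adjacent carbons C8a and C4a, and the benzylic position of C2 next to ring B. A chiral-acid-catalysed oxa-[4+2] (Prins-type) annulation joins a hexasubstituted salicylaldehyde to 4-acetoxystyrene, forging both bonds, closing ring C and fixing C2 as S in one operation. The aldehyde already carries the C8 methyl, the C6 prenyl, MOM ethers on O5 and O7, and O1 as its only free phenol. Oxidation at C4 and one acidic unmasking complete the target.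

Key step: step 7

Assumption: IDPi stands for the confined acid HN[P(=NSO2CF3)(O,O′-3,3′-Ar2-1,1′-binaphthyl-2,2′-diolate)]2 with Ar = 3,5-(CF3)2C6H3. Its sense of induction cannot be derived beforehand, so whichever enantiomer of the acid favours 2S is used.

Step 1
Reactants: 1 2,4,6-trihydroxybenzaldehyde
Product: 2 2-hydroxy-4,6-bis(methoxymethoxy)benzaldehyde
Conditions: MOMCl (2.2 equiv), i-Pr2NEt, CH2Cl2, 0 °C → rt
Reagents that add atoms: chloromethyl methyl ether (MOMCl), COCCl
Why: MOM protection by O-alkylation: the two ortho hydroxyls are equivalent and whichever remains is tied to the formyl oxygen by a strong hydrogen bond, so two equivalents of MOMCl should stop at the 4,6-bis-ether.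

Step 2
Reactants: 2 2-hydroxy-4,6-bis(methoxymethoxy)benzaldehyde
Product: 4 3,5-bis(methoxymethoxy)-2-methylphenol, via aryl methyl carbonate 3 (not isolated)
Conditions: ClCO2Me (1.05 equiv), Et3N, THF, 0 °C; then NaBH4, H2O, 0 °C → rt
Reagents that add atoms: methyl chloroformate, COC(=O)Cl (its atoms are held by 3 only and leave again on the way to 4)
Why: ortho-Hydroxyl-assisted deoxygenation through an ortho-quinone methide: hydride reduces the aldehyde of 3, the carbonate shifts to the new benzylic alkoxide and is expelled by the phenoxide, and a second hydride adds to the exocyclic methylene, all under basic conditions that MOM ethers tolerate.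

Step 3
Reactants: 4 3,5-bis(methoxymethoxy)-2-methylphenol
Product: 5 tert-butyl[3,5-bis(methoxymethoxy)-2-methylphenoxy]dimethylsilane
Conditions: TBSCl, imidazole, DMF, rt
Reagents that add atoms: tert-butyldimethylsilyl chloride, CC(C)(C)[Si](C)(C)Cl
Why: Routine imidazole-promoted silylation removes the acidic proton before the organolithium step and puts a bulky, non-coordinating group next to the ring position that must stay untouched.

Step 4
Reactants: 5 tert-butyl[3,5-bis(methoxymethoxy)-2-methylphenoxy]dimethylsilane; 6 prenyl bromide (1-bromo-3-methylbut-2-ene)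
Product: 8 tert-butyl[3,5-bis(methoxymethoxy)-2-methyl-4-(3-methylbut-2-enyl)phenoxy]dimethylsilane, via aryllithium 7 (not isolated)
Conditions: n-BuLi, THF, 0 °C; then CuI (10 mol%), 6, −78 °C → rt
Reagents that add atoms: n-butyllithium, [Li]CCCC (lithium, held by 7 only)
Why: Directed ortho-metalation followed by copper-assisted SN2 allylation: the two MOM ethers chelate lithium and together acidify the C–H between them, whereas the other ring C–H is shielded by OTBS, and the soft aryl-copper species attacks the primary carbon of 6 to give the linear prenyl group.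

Step 5
Reactants: 8 tert-butyl[3,5-bis(methoxymethoxy)-2-methyl-4-(3-methylbut-2-enyl)phenoxy]dimethylsilane
Product: 9 3,5-bis(methoxymethoxy)-2-methyl-4-(3-methylbut-2-enyl)phenol
Conditions: TBAF, THF, 0 °C
Reagents that add atoms: none
Why: Fluoride-driven cleavage of the aryl silyl ether (strong Si–F bond) frees the phenol without touching the MOM ethers or the alkene.

Step 6
Reactants: 9 3,5-bis(methoxymethoxy)-2-methyl-4-(3-methylbut-2-enyl)phenol
Product: 10 2-hydroxy-4,6-bis(methoxymethoxy)-3-methyl-5-(3-methylbut-2-enyl)benzaldehyde
Conditions: MgCl2 (anhydrous), Et3N, (CH2O)n, MeCN, reflux; cold dilute citric acid work-up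
Reagents that add atoms: paraformaldehyde (as formaldehyde), C=O
Why: Casnati–Skattebøl ortho-formylation: the magnesium phenoxide delivers formaldehyde to the only unsubstituted ring carbon, which is ortho to the phenol, and a second formaldehyde takes up hydride from the benzylic alkoxide, under mildly basic conditions harmless to MOM ethers and prenyl.

Step 7
Reactants: 10 2-hydroxy-4,6-bis(methoxymethoxy)-3-methyl-5-(3-methylbut-2-enyl)benzaldehyde; 11 4-acetoxystyrene (4-ethenylphenyl acetate)
Product: 12 4-[(2S,4S)-4-hydroxy-5,7-bis(methoxymethoxy)-8-methyl-6-(3-methylbut-2-enyl)chroman-2-yl]phenyl acetate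
Conditions: IDPi (5 mol%, enantiomer chosen for the 2S configuration of 12), 11 (3 equiv, slow addition), CHCl3, −40 °C, no drying agent; Et3N quench at −40 °C
Reagents that add atoms: none
Why: Proposed new method: the acid protonates the formyl oxygen of 10, already polarised by the O1–H hydrogen bond, to a hydroxy-substituted ortho-quinone-methide-type cation that stays paired with the chiral anion, the CH2 terminus of 11 (future C3) attacks C4, and O1 collapses onto the developing benzylic cation at C2 while its proton returns to the anion. The closest known reaction types are asymmetric Prins reactions of styrenes with aldehydes under confined chiral Brønsted acids and acid-catalysed [4+2] additions of styrenes to alkoxy ortho-quinone-methide cations derived from salicylaldehydes, which give 4-alkoxy-2-arylchromans, so the free 4-hydroxy outcome, the intermolecular enantiocontrol and the crowded aldehyde are the untested parts. Ring C closes by intermolecular inverse-electron-demand oxa-[4+2] cycloaddition (O1, C8a, C4a and C4 as the four-atom partner, C3 and C2 as the two-atom partner), and in the stepwise limit the closure is the six-membered capture by O1 of a C2 cation whose stabilising C2–C1′ π-bond lies outside the new ring, that is a 6-exo-type and not an endo-type closure. C2 is controlled by the catalyst alone, whose confined anion blocks one face of the bound styrene so that O1 bonds from the other to give 2S, whereas C4 follows from the endo-like arrangement that sets aryl and hydroxyl cis (4S) and is of no consequence because step 8 erases it. Regioselectivity is secured by the substrate, since O1 is the only free phenol and is ortho to the formyl group, and since 11 can carry positive charge only at its benzylic carbon. Chemoselectivity is needed against the MOM acetals, the prenyl alkene and the new carbinol, and it rests on the formyl oxygen being the most basic site that holds the catalytic proton, on the prenyl group being meta to the aldehyde (no intramolecular ene path), flanked by two MOM ethers and outnumbered by 11, on both MOM ethers being twisted out of conjugation by their two ortho neighbours so that C4–OH ionises less easily, and on the weakly donating acetoxy group that keeps the new C2–O1 bond from ionising again.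

Step 8
Reactants: 12 4-[(2S,4S)-4-hydroxy-5,7-bis(methoxymethoxy)-8-methyl-6-(3-methylbut-2-enyl)chroman-2-yl]phenyl acetate
Product: 13 4-[(2S)-5,7-bis(methoxymethoxy)-8-methyl-6-(3-methylbut-2-enyl)-4-oxochroman-2-yl]phenyl acetate
Conditions: Dess–Martin periodinane, pyridine, CH2Cl2, 0 °C → rt
Reagents that add atoms: none
Why: Dess–Martin oxidation of the secondary benzylic alcohol is fast, non-basic and indifferent to the trisubstituted alkene, MOM ethers and acetate, it removes the C4 stereocentre, and C2 is untouched because no phenoxide or enolate that could open ring C is formed.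

Step 9
Reactants: 13 4-[(2S)-5,7-bis(methoxymethoxy)-8-methyl-6-(3-methylbut-2-enyl)-4-oxochroman-2-yl]phenyl acetate
Product: 14 (2S)-5,7-dihydroxy-2-(4-hydroxyphenyl)-8-methyl-6-(3-methylbut-2-enyl)chroman-4-one
Conditions: HCl (1.25 M in MeOH), 35 °C
Reagents that add atoms: none
Why: Acid-catalysed transacetalisation of both MOM ethers and transesterification of the aryl acetate with methanol unmask all three phenols in one operation, and the acidic medium avoids the phenoxide-triggered retro-oxa-Michael opening of ring C that would racemise C2.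

Compound list
1 | 2,4,6-trihydroxybenzaldehyde | O=Cc1c(O)cc(O)cc1O | starting material
2 | 2-hydroxy-4,6-bis(methoxymethoxy)benzaldehyde | O=Cc1c(O)cc(OCOC)cc1OCOC | intermediate
3 | 2-formyl-3,5-bis(methoxymethoxy)phenyl methyl carbonate | COC(=O)Oc1cc(OCOC)cc(OCOC)c1C=O | intermediate
4 | 3,5-bis(methoxymethoxy)-2-methylphenol | Cc1c(O)cc(OCOC)cc1OCOC | intermediate
5 | tert-butyl[3,5-bis(methoxymethoxy)-2-methylphenoxy]dimethylsilane | Cc1c(O[Si](C)(C)C(C)(C)C)cc(OCOC)cc1OCOC | intermediate
6 | prenyl bromide (1-bromo-3-methylbut-2-ene) | CC(C)=CCBr | starting material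
7 | [4-(tert-butyldimethylsilyloxy)-2,6-bis(methoxymethoxy)-3-methylphenyl]lithium | Cc1c(O[Si](C)(C)C(C)(C)C)cc(OCOC)c([Li])c1OCOC | intermediate
8 | tert-butyl[3,5-bis(methoxymethoxy)-2-methyl-4-(3-methylbut-2-enyl)phenoxy]dimethylsilane | Cc1c(O[Si](C)(C)C(C)(C)C)cc(OCOC)c(CC=C(C)C)c1OCOC | intermediate
9 | 3,5-bis(methoxymethoxy)-2-methyl-4-(3-methylbut-2-enyl)phenol | Cc1c(O)cc(OCOC)c(CC=C(C)C)c1OCOC | intermediate
10 | 2-hydroxy-4,6-bis(methoxymethoxy)-3-methyl-5-(3-methylbut-2-enyl)benzaldehyde | O=Cc1c(O)c(C)c(OCOC)c(CC=C(C)C)c1OCOC | intermediate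
11 | 4-acetoxystyrene (4-ethenylphenyl acetate) | CC(=O)Oc1ccc(C=C)cc1 | starting material
12 | 4-[(2S,4S)-4-hydroxy-5,7-bis(methoxymethoxy)-8-methyl-6-(3-methylbut-2-enyl)chroman-2-yl]phenyl acetate (2,4-cis) | O[C@H]1C[C@@H](c2ccc(OC(C)=O)cc2)Oc2c(C)c(OCOC)c(CC=C(C)C)c(OCOC)c12 | intermediate
13 | 4-[(2S)-5,7-bis(methoxymethoxy)-8-methyl-6-(3-methylbut-2-enyl)-4-oxochroman-2-yl]phenyl acetate | O=C1C[C@@H](c2ccc(OC(C)=O)cc2)Oc2c(C)c(OCOC)c(CC=C(C)C)c(OCOC)c12 | intermediate
14 | (2S)-5,7-dihydroxy-2-(4-hydroxyphenyl)-8-methyl-6-(3-methylbut-2-enyl)chroman-4-one | CC(C)=CCc1c(O)c(C)c2c(c1O)C(=O)C[C@@H](c1ccc(O)cc1)O2 | target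

Total step count: 9. Longest linear sequence: 9 steps (1 → 14). Compounds 6 and 11 are bought.

Steps most likely to fail

Step 7. Several processes can defeat it:
- The acid may ionise a MOM acetal or the freshly formed C4 carbinol, leading to elimination, ether formation or a second styrene addition.
- The acid may engage the prenyl alkene.
- The acid may oligomerise the styrene.
- The anion may differentiate the styrene faces poorly.

The fallback uses only known chemistry, sets out from 10 and comes back at 14. Addition of MeMgBr (excess, THF, 0 °C) to the formyl group should give the 1-arylethanol F1. Oxidation with MnO2 (CH2Cl2, rt) should give the ortho-hydroxyacetophenone F2. Claisen–Schmidt condensation with commercial 4-(methoxymethoxy)benzaldehyde (KOH, EtOH, rt) should give the (E)-chalcone F3. NaOAc in refluxing EtOH should give the racemic flavanone F4 by oxa-Michael closure through O1, the only free phenol. The racemate is then resolved kinetically by Noyori-type asymmetric transfer hydrogenation. This uses RuCl(p-cymene)(TsDPEN), in the antipode that reduces the 2R ketone faster, with HCO2H/Et3N in EtOAc. It should leave the (2S)-flavanone F5 and turn its mirror image into the cis-flavan-4-ol F6, which is separated. The conditions of step 9 then convert F5 into 14.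

Step 9. A neighbouring phenol or methanol may add across the protonated prenyl alkene, and prolonged acid may slowly open ring C and erode C2. The fallback avoids protic acid altogether, sets out from 13 and comes back at 14. TMSOTf and 2,2′-bipyridyl (MeCN, 0 °C → rt) exchange both aryl MOM ethers for silyl ethers to give the bis(trimethylsilyl) ether F8. Added water releases the 5,7-diphenol 4′-acetate F9. Lipase-catalysed alcoholysis (Candida antarctica lipase B, n-BuOH, MTBE, 40 °C) then removes the acetate at neutral pH.

Step 4. The allylation may proceed in the SN2′ sense and attach the prenyl unit through its tertiary carbon, or the coupling may be sluggish at the doubly flanked carbanion. The fallback sets out from 5 and comes back at 8. The same aryllithium 7 is quenched with allyl bromide, which has no regiochemical ambiguity, to give the allylarene F7. Olefin cross-metathesis with 2-methylbut-2-ene (second-generation Grubbs catalyst, CH2Cl2, 40 °C) then builds the trisubstituted alkene of 8.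

Further compounds
F1 | step 7 | 1-[2-hydroxy-4,6-bis(methoxymethoxy)-3-methyl-5-(3-methylbut-2-enyl)phenyl]ethanol (racemic) | CC(O)c1c(O)c(C)c(OCOC)c(CC=C(C)C)c1OCOC
F2 | step 7 | 1-[2-hydroxy-4,6-bis(methoxymethoxy)-3-methyl-5-(3-methylbut-2-enyl)phenyl]ethanone | CC(=O)c1c(O)c(C)c(OCOC)c(CC=C(C)C)c1OCOC
F3 | step 7 | (E)-1-[2-hydroxy-4,6-bis(methoxymethoxy)-3-methyl-5-(3-methylbut-2-enyl)phenyl]-3-[4-(methoxymethoxy)phenyl]prop-2-en-1-one | O=C(/C=C/c1ccc(OCOC)cc1)c1c(O)c(C)c(OCOC)c(CC=C(C)C)c1OCOC
F4 | step 7 | rac-5,7-bis(methoxymethoxy)-2-[4-(methoxymethoxy)phenyl]-8-methyl-6-(3-methylbut-2-enyl)chroman-4-one | O=C1CC(c2ccc(OCOC)cc2)Oc2c(C)c(OCOC)c(CC=C(C)C)c(OCOC)c12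
F5 | step 7 | (2S)-5,7-bis(methoxymethoxy)-2-[4-(methoxymethoxy)phenyl]-8-methyl-6-(3-methylbut-2-enyl)chroman-4-one | O=C1C[C@@H](c2ccc(OCOC)cc2)Oc2c(C)c(OCOC)c(CC=C(C)C)c(OCOC)c12
F6 | step 7 | (2R,4R)-5,7-bis(methoxymethoxy)-2-[4-(methoxymethoxy)phenyl]-8-methyl-6-(3-methylbut-2-enyl)chroman-4-ol | O[C@@H]1C[C@H](c2ccc(OCOC)cc2)Oc2c(C)c(OCOC)c(CC=C(C)C)c(OCOC)c12
F7 | step 4 | tert-butyl[3,5-bis(methoxymethoxy)-2-methyl-4-(prop-2-enyl)phenoxy]dimethylsilane | Cc1c(O[Si](C)(C)C(C)(C)C)cc(OCOC)c(CC=C)c1OCOC
F8 | step 9 | 4-[(2S)-8-methyl-6-(3-methylbut-2-enyl)-4-oxo-5,7-bis(trimethylsilyloxy)chroman-2-yl]phenyl acetate | O=C1C[C@@H](c2ccc(OC(C)=O)cc2)Oc2c(C)c(O[Si](C)(C)C)c(CC=C(C)C)c(O[Si](C)(C)C)c12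
F9 | step 9 | 4-[(2S)-5,7-dihydroxy-8-methyl-6-(3-methylbut-2-enyl)-4-oxochroman-2-yl]phenyl acetate | O=C1C[C@@H](c2ccc(OC(C)=O)cc2)Oc2c(C)c(O)c(CC=C(C)C)c(O)c12
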